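## Retrosynthetic overview

1. Target 38 ⇐ heptabenzyl ether 37 (BCl3 debenzylation) ⇐ Friedel–Crafts union at the diarylmethine carbon: benzofuran carbinol 17 (as cation) plus the free resorcinol ring B of oxolane fragment 36.
2. 17 ⇐ Heck reaction (chalcone) and aryl Grignard addition on 3-formyl-dihydrobenzofuran 11 ⇐ trans-dihydrobenzofuran 10 ⇐ aromatic Claisen rearrangement of lactate-derived aryl allyl ether 8 (C3–aryl bond, 1,3-chirality transfer; key step), then cationic ring closure.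
3. 36 ⇐ oxolane from 2,3-dihydrofuran 31 by aldehyde addition at C4 and oxocarbenium reduction at C5 ⇐ keto aldehyde 26 plus ring B Grignard ⇐ (R)-4-benzylbutyrolactone 22 ⇐ (R)-epichlorohydrin plus malonate.
4. Ring order: dihydrobenzofuran (step 4); cyclopropane-fused lactone, then opened (steps 9–12); 2,3-dihydrofuran (step 15); oxolane (step 17). All seven stereocentres are relayed from ethyl (S)-lactate and (R)-epichlorohydrin.

Assumption: compounds 6, 12 and 15 are taken as catalogue items; oxolane locants are O1, C2 (ring B aryl), C3 (benzyl), C4 (acyl), C5 (4-oxyphenyl). Where a CIP descriptor of an intermediate differs from the target's, only substituent priorities have changed, not the geometry.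

## Route

Step 1
Reactants: 1 4-iodophenol; 2 ethyl (S)-lactate
Product: 3 ethyl (2R)-2-(4-iodophenoxy)propanoate
Conditions: PPh3, DIAD, THF, 0 °C → rt
Reagents that add atoms: none
Why: Mitsunobu etherification runs by SN2 inversion at the lactate carbon, so the bought (S) centre becomes the (R) aryl ether that steers step 4.

Step 2
Reactants: 3 ethyl (2R)-2-(4-iodophenoxy)propanoate
Product: 5 (2E,4R)-4-(4-iodophenoxy)pent-2-enal, via aldehyde 4 (not isolated)
Conditions: (Me2CHCH2)2AlH (DIBAL-H), CH2Cl2, −78 °C; then Ph3P=CHCHO, −78 °C → rt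
Reagents that add atoms: (triphenylphosphoranylidene)acetaldehyde, O=CC=P(c1ccccc1)(c1ccccc1)c1ccccc1
Why: Half-reduction of the ester stops at the aluminium hemiacetal, and the Wittig reaction with a stabilised ylide gives the (E)-enal without exposing the α-aryloxy aldehyde to base.

Step 3
Reactants: 5 (2E,4R)-4-(4-iodophenoxy)pent-2-enal; 6 [4-(benzyloxy)phenyl]magnesium bromide
Product: 8 tert-butyl{[(2E,4R)-1-[4-(benzyloxy)phenyl]-4-(4-iodophenoxy)pent-2-en-1-yl]oxy}dimethylsilane (C1 epimers), via alcohol 7 (not isolated)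
Conditions: THF, −78 °C; aq. NH4Cl; crude 7: TBSCl, imidazole, DMF, rt
Reagents that add atoms: tert-butyldimethylsilyl chloride, CC(C)(C)[Si](C)(C)Cl
Why: 1,2-Grignard addition to the enal followed by silylation; the new carbinol centre is left uncontrolled because it is ionised in step 4.

Step 4
Reactants: 8 silyl ether (C1 epimers)
Product: 10 (2S,3S)-2-[4-(benzyloxy)phenyl]-5-iodo-3-[(1E)-prop-1-en-1-yl]-2,3-dihydro-1-benzofuran, via phenol 9 (not isolated)
Conditions: 1,2-dichlorobenzene, 180 °C, 4 h; cool, dilute with CH2Cl2, TsOH·H2O (10 mol %), 0 °C → rt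
Reagents that add atoms: none
Why: The aromatic Claisen rearrangement ([3,3]-sigmatropic, chair with methyl equatorial, para position blocked by iodine) forms the C3–aryl bond suprafacially, turning the (R) C–O centre into the (S) benzylic carbon and an (E)-propenyl group; acid then ionises the 4-alkoxybenzylic silyl ether and the phenol closes the ring reversibly to the trans-2,3 isomer.

Step 5
Reactants: 10 (2S,3S)-propenyl dihydrobenzofuran
Product: 11 (2S,3S)-2-[4-(benzyloxy)phenyl]-5-iodo-2,3-dihydro-1-benzofuran-3-carbaldehyde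
Conditions: OsO4 (2 mol %), NaIO4, 2,6-lutidine, dioxane–H2O 3:1, rt
Reagents that add atoms: sodium periodate, [Na+].[O-]I(=O)(=O)=O
Why: Lemieux–Johnson cleavage of the only alkene under near-neutral conditions; the trans aldehyde is also the thermodynamic C3 epimer and is used at once.

Step 6
Reactants: 11 (2S,3S)-aldehyde; 12 2,4-bis(benzyloxy)-1-bromobenzene
Product: 14 [2,4-bis(benzyloxy)phenyl]{(2S,3R)-2-[4-(benzyloxy)phenyl]-5-iodo-2,3-dihydro-1-benzofuran-3-yl}methanol (carbinol epimers), via arylmagnesium bromide 13 (not isolated)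
Conditions: 12, Mg, THF, 45 °C; then 11, −78 °C; aq. NH4Cl
Reagents that add atoms: none
Why: Grignard addition at low temperature outruns enolisation of the α-aryl aldehyde; the carbinol centre is ionised in step 20 and needs no control.

Step 7
Reactants: 15 1-[2,4-bis(benzyloxy)phenyl]ethan-1-one
Product: 16 1-[2,4-bis(benzyloxy)phenyl]prop-2-en-1-one
Conditions: (CH2O)n, diisopropylammonium trifluoroacetate, CF3CO2H (10 mol %), THF, reflux
Reagents that add atoms: formaldehyde (as paraformaldehyde), C=O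
Why: Mannich-type α-methylenation (aminomethylation then elimination) converts the aryl methyl ketone into the aryl vinyl ketone in one operation.

Step 8
Reactants: 14 iodo carbinol; 16 aryl vinyl ketone
Product: 17 (2E)-1-[2,4-bis(benzyloxy)phenyl]-3-{(2S,3R)-2-[4-(benzyloxy)phenyl]-3-[[2,4-bis(benzyloxy)phenyl](hydroxy)methyl]-2,3-dihydro-1-benzofuran-5-yl}prop-2-en-1-one (carbinol epimers)
Conditions: Pd(OAc)2 (5 mol %), n-Bu4NCl, NaHCO3, DMF, 50 °C
Reagents that add atoms: none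
Why: Heck reaction under Jeffery conditions (zerovalent palladium formed in situ) couples the aryl iodide with the enone to give the (E)-chalcone at a temperature the benzylic alcohol tolerates.

Step 9
Reactants: 18 (R)-epichlorohydrin; 19 dimethyl malonate
Product: 20 methyl (1S,5R)-2-oxo-3-oxabicyclo[3.1.0]hexane-1-carboxylate
Conditions: NaOMe, MeOH, 0 °C → reflux
Reagents that add atoms: none
Why: Malonate opens the epoxide at CH2, the alkoxide re-forms an epoxide by displacing chloride, and 3-exo-tet cyclopropanation with inversion followed by lactonisation relays the bought stereocentre into the bicyclic lactone.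

Step 10
Reactants: 20 bicyclic lactone; 6 [4-(benzyloxy)phenyl]magnesium bromide
Product: 21 methyl (3S,4R)-4-[4-(benzyloxy)benzyl]-2-oxooxolane-3-carboxylate
Conditions: CuI (10 mol %), THF, −30 → 0 °C; aq. NH4Cl
Reagents that add atoms: none
Why: Copper-catalysed homoconjugate addition of the aryl Grignard opens the doubly activated cyclopropane at its CH2 without touching the stereocentre; the acidic α-centre settles trans.

Step 11
Reactants: 21 malonate-type lactone
Product: 22 (4R)-4-[4-(benzyloxy)benzyl]oxolan-2-one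
Conditions: LiCl, DMSO–H2O, 140 °C
Reagents that add atoms: none
Why: Krapcho dealkoxycarbonylation removes the ester and leaves the β-stereocentre untouched.

Step 12
Reactants: 22 (4R)-lactone; 23 1-(benzyloxy)-4-bromobenzene
Product: 25 (3R)-1-[4-(benzyloxy)phenyl]-3-[4-(benzyloxy)benzyl]-4-hydroxybutan-1-one, via aryllithium 24 (not isolated)
Conditions: 23, n-BuLi, THF, −78 °C; then 22, −78 °C; aq. NH4Cl
Reagents that add atoms: none
Why: Bromine–lithium exchange, then single addition of the aryllithium to the lactone (the lithium hemiketal is stable at −78 °C), gives the γ-hydroxy aryl ketone.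

Step 13
Reactants: 25 (3R)-hydroxy ketone
Product: 26 (2R)-2-[4-(benzyloxy)benzyl]-4-[4-(benzyloxy)phenyl]-4-oxobutanal
Conditions: Dess–Martin periodinane, pyridine, CH2Cl2, 0 °C
Reagents that add atoms: none
Why: Buffered Dess–Martin oxidation gives the aldehyde without epimerising the α-centre or inducing furan formation; 26 is used crude.

Step 14
Reactants: 27 4-bromobenzene-1,3-diol
Product: 28 [(4-bromo-1,3-phenylene)bis(oxy)]bis(tert-butyldimethylsilane)
Conditions: TBSCl, imidazole, DMF, rt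
Reagents that add atoms: tert-butyldimethylsilyl chloride, CC(C)(C)[Si](C)(C)Cl
Why: Silylation masks both phenols of ring B with groups that survive Grignard formation and are removed by mild methanolysis in step 19.

Step 15
Reactants: 26 (2R)-keto aldehyde; 28 bis-silyl ether of 4-bromoresorcinol
Product: 31 (2R,3R)-3-[4-(benzyloxy)benzyl]-5-[4-(benzyloxy)phenyl]-2-{2,4-bis[(tert-butyldimethylsilyl)oxy]phenyl}-2,3-dihydrofuran, via arylmagnesium bromide 29 (not isolated), via hydroxy ketone 30 (not isolated)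
Conditions: 28, Mg, THF, 45 °C; then 26, −78 °C; aq. NH4Cl; crude 30: TsOH·H2O (5 mol %), 4 Å MS, CH2Cl2, rt
Reagents that add atoms: none
Why: The Grignard adds chemoselectively to the aldehyde beside the deactivated aryl ketone, and acid-catalysed cyclodehydration (hemiketal to enol ether) gives the dihydrofuran, in which C2 equilibrates by reversible benzylic ionisation to trans relative to the epichlorohydrin-derived C3.

Step 16
Reactants: 32 2,4-dihydroxybenzaldehyde
Product: 33 4-formyl-1,3-phenylene diacetate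
Conditions: Ac2O, pyridine, DMAP (cat.), CH2Cl2, rt
Reagents that add atoms: acetic anhydride, CC(=O)OC(C)=O
Why: Acetylation makes the aldehyde electron-poor, so the benzylic oxygen created in step 17 is not ionised by the Lewis acid.

Step 17
Reactants: 31 (2R,3R)-dihydrofuran; 33 4-formyl-1,3-phenylene diacetate
Product: 34 (2R,3R,4S,5S)-3-[4-(benzyloxy)benzyl]-5-[4-(benzyloxy)phenyl]-2-{2,4-bis[(tert-butyldimethylsilyl)oxy]phenyl}-4-[(2,4-diacetoxyphenyl)(hydroxy)methyl]oxolane (carbinol epimers)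
Conditions: BF3·OEt2 (1.2 equiv), Et3SiH (3 equiv), CH2Cl2, −78 °C; H2O quench
Reagents that add atoms: none
Why: Prins/Mukaiyama-type addition of the cyclic enol ether to the activated aldehyde occurs anti to the C3 benzyl group (sets C4); ionic hydrogenation of the aryl-stabilised oxocarbenium ion by Et3SiH then occurs anti to the new C4 substituent, placing the C5 aryl cis to it, as in hemiketal reductions used for lignans.

Step 18
Reactants: 34 oxolane carbinol
Product: 35 (2R,3R,4R,5S)-3-[4-(benzyloxy)benzyl]-5-[4-(benzyloxy)phenyl]-2-{2,4-bis[(tert-butyldimethylsilyl)oxy]phenyl}-4-(2,4-diacetoxybenzoyl)oxolane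
Conditions: Dess–Martin periodinane, pyridine, CH2Cl2, 0 °C
Reagents that add atoms: none
Why: Dess–Martin oxidation converges both carbinol epimers on the aryl ketone under buffered conditions that do not epimerise C4.

Step 19
Reactants: 35 diacetate bis-silyl ether
Product: 36 (2R,3R,4R,5S)-3-[4-(benzyloxy)benzyl]-5-[4-(benzyloxy)phenyl]-4-(2,4-dihydroxybenzoyl)-2-(2,4-dihydroxyphenyl)oxolane
Conditions: K2CO3, MeOH, 0 °C → rt; pH 6 phosphate buffer
Reagents that add atoms: none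
Why: Base-catalysed methanolysis cleaves the aryl acetates and aryl silyl ethers together; the ortho-phenoxide formed on the ketone ring lowers the acidity of C4–H during the short cold exposure.

Step 20
Reactants: 17 benzofuran carbinol; 36 oxolane tetraphenol
Product: 37 (2E)-1-[2,4-bis(benzyloxy)phenyl]-3-{(2S,3S)-2-[4-(benzyloxy)phenyl]-3-[(S)-[2,4-bis(benzyloxy)phenyl]{5-[(2R,3R,4R,5S)-3-[4-(benzyloxy)benzyl]-5-[4-(benzyloxy)phenyl]-4-(2,4-dihydroxybenzoyl)oxolan-2-yl]-2,4-dihydroxyphenyl}methyl]-2,3-dihydro-1-benzofuran-5-yl}prop-2-en-1-one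
Conditions: TsOH·H2O (10 mol %), (CF3)2CHOH–CH2Cl2 1:4, −20 → 0 °C; 17 added slowly to 36 (1.3 equiv)
Reagents that add atoms: none
Why: Friedel–Crafts alkylation: the 2,4-dialkoxybenzylic cation from 17 is trapped by the most nucleophilic arene present, free resorcinol ring B, para to one OH and ortho to the other; with C3–H eclipsing the cation plane the arene enters anti to C2, which gives the target methine geometry.

Step 21
Reactants: 37 heptabenzyl ether
Product: 38 target (CNP0225254.5)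
Conditions: BCl3 (1 M in CH2Cl2, excess), C6HMe5, CH2Cl2, −78 °C; then H2O–THF
Reagents that add atoms: none
Why: Lewis-acid debenzylation with pentamethylbenzene as cation scavenger removes all seven benzyl ethers at −78 °C without reducing the enone or opening the two benzylic cyclic ethers.

## Compound list

1 | 4-iodophenol | Oc1ccc(I)cc1 | starting material
2 | ethyl (S)-lactate | C[C@H](O)C(=O)OCC | starting material
3 | ethyl (2R)-2-(4-iodophenoxy)propanoate | C[C@@H](Oc1ccc(I)cc1)C(=O)OCC | intermediate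
4 | (2R)-2-(4-iodophenoxy)propanal | C[C@@H](Oc1ccc(I)cc1)C=O | intermediate
5 | (2E,4R)-4-(4-iodophenoxy)pent-2-enal | C[C@@H](Oc1ccc(I)cc1)/C=C/C=O | intermediate
6 | [4-(benzyloxy)phenyl]magnesium bromide (THF solution) | Br[Mg]c1ccc(OCc2ccccc2)cc1 | starting material
7 | (2E,4R)-1-[4-(benzyloxy)phenyl]-4-(4-iodophenoxy)pent-2-en-1-ol (C1 epimers) | C[C@@H](Oc1ccc(I)cc1)/C=C/C(O)c1ccc(OCc2ccccc2)cc1 | intermediate
8 | tert-butyl{[(2E,4R)-1-[4-(benzyloxy)phenyl]-4-(4-iodophenoxy)pent-2-en-1-yl]oxy}dimethylsilane (C1 epimers) | C[C@@H](Oc1ccc(I)cc1)/C=C/C(O[Si](C)(C)C(C)(C)C)c1ccc(OCc2ccccc2)cc1 | intermediate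
9 | 2-{(2S,3E)-1-[4-(benzyloxy)phenyl]-1-[(tert-butyldimethylsilyl)oxy]pent-3-en-2-yl}-4-iodophenol (C1 epimers) | Oc1ccc(I)cc1[C@H](/C=C/C)C(O[Si](C)(C)C(C)(C)C)c1ccc(OCc2ccccc2)cc1 | intermediate
10 | (2S,3S)-2-[4-(benzyloxy)phenyl]-5-iodo-3-[(1E)-prop-1-en-1-yl]-2,3-dihydro-1-benzofuran (trans) | Ic1ccc2c(c1)[C@H](/C=C/C)[C@@H](c1ccc(OCc3ccccc3)cc1)O2 | intermediate
11 | (2S,3S)-2-[4-(benzyloxy)phenyl]-5-iodo-2,3-dihydro-1-benzofuran-3-carbaldehyde (trans) | Ic1ccc2c(c1)[C@H](C=O)[C@@H](c1ccc(OCc3ccccc3)cc1)O2 | intermediate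
12 | 2,4-bis(benzyloxy)-1-bromobenzene | Brc1ccc(OCc2ccccc2)cc1OCc1ccccc1 | starting material
13 | [2,4-bis(benzyloxy)phenyl]magnesium bromide | Br[Mg]c1ccc(OCc2ccccc2)cc1OCc1ccccc1 | intermediate
14 | [2,4-bis(benzyloxy)phenyl]{(2S,3R)-2-[4-(benzyloxy)phenyl]-5-iodo-2,3-dihydro-1-benzofuran-3-yl}methanol (trans ring, carbinol epimers) | Ic1ccc2c(c1)[C@H](C(O)c1ccc(OCc3ccccc3)cc1OCc1ccccc1)[C@@H](c1ccc(OCc3ccccc3)cc1)O2 | intermediate
15 | 1-[2,4-bis(benzyloxy)phenyl]ethan-1-one | CC(=O)c1ccc(OCc2ccccc2)cc1OCc1ccccc1 | starting material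
16 | 1-[2,4-bis(benzyloxy)phenyl]prop-2-en-1-one | C=CC(=O)c1ccc(OCc2ccccc2)cc1OCc1ccccc1 | intermediate
17 | (2E)-1-[2,4-bis(benzyloxy)phenyl]-3-{(2S,3R)-2-[4-(benzyloxy)phenyl]-3-[[2,4-bis(benzyloxy)phenyl](hydroxy)methyl]-2,3-dihydro-1-benzofuran-5-yl}prop-2-en-1-one (carbinol epimers) | O=C(/C=C/c1ccc2c(c1)[C@H](C(O)c1ccc(OCc3ccccc3)cc1OCc1ccccc1)[C@@H](c1ccc(OCc3ccccc3)cc1)O2)c1ccc(OCc2ccccc2)cc1OCc1ccccc1 | intermediate
18 | (R)-epichlorohydrin | ClC[C@H]1CO1 | starting material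
19 | dimethyl malonate | COC(=O)CC(=O)OC | starting material
20 | methyl (1S,5R)-2-oxo-3-oxabicyclo[3.1.0]hexane-1-carboxylate | O=C1OC[C@@H]2C[C@]12C(=O)OC | intermediate
21 | methyl (3S,4R)-4-[4-(benzyloxy)benzyl]-2-oxooxolane-3-carboxylate (trans) | O=C1OC[C@H](Cc2ccc(OCc3ccccc3)cc2)[C@H]1C(=O)OC | intermediate
22 | (4R)-4-[4-(benzyloxy)benzyl]oxolan-2-one | O=C1OC[C@H](Cc2ccc(OCc3ccccc3)cc2)C1 | intermediate
23 | 1-(benzyloxy)-4-bromobenzene | Brc1ccc(OCc2ccccc2)cc1 | starting material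
24 | [4-(benzyloxy)phenyl]lithium | [Li]c1ccc(OCc2ccccc2)cc1 | intermediate
25 | (3R)-1-[4-(benzyloxy)phenyl]-3-[4-(benzyloxy)benzyl]-4-hydroxybutan-1-one | OC[C@H](Cc1ccc(OCc2ccccc2)cc1)CC(=O)c1ccc(OCc2ccccc2)cc1 | intermediate
26 | (2R)-2-[4-(benzyloxy)benzyl]-4-[4-(benzyloxy)phenyl]-4-oxobutanal | O=C[C@H](Cc1ccc(OCc2ccccc2)cc1)CC(=O)c1ccc(OCc2ccccc2)cc1 | intermediate
27 | 4-bromobenzene-1,3-diol | Oc1ccc(Br)c(O)c1 | starting material
28 | [(4-bromo-1,3-phenylene)bis(oxy)]bis(tert-butyldimethylsilane) | CC(C)(C)[Si](C)(C)Oc1ccc(Br)c(O[Si](C)(C)C(C)(C)C)c1 | intermediate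
29 | {2,4-bis[(tert-butyldimethylsilyl)oxy]phenyl}magnesium bromide | CC(C)(C)[Si](C)(C)Oc1ccc([Mg]Br)c(O[Si](C)(C)C(C)(C)C)c1 | intermediate
30 | (3R)-3-[4-(benzyloxy)benzyl]-1-[4-(benzyloxy)phenyl]-4-{2,4-bis[(tert-butyldimethylsilyl)oxy]phenyl}-4-hydroxybutan-1-one (C4 epimers) | CC(C)(C)[Si](C)(C)Oc1ccc(C(O)[C@H](Cc2ccc(OCc3ccccc3)cc2)CC(=O)c2ccc(OCc3ccccc3)cc2)c(O[Si](C)(C)C(C)(C)C)c1 | intermediate
31 | (2R,3R)-3-[4-(benzyloxy)benzyl]-5-[4-(benzyloxy)phenyl]-2-{2,4-bis[(tert-butyldimethylsilyl)oxy]phenyl}-2,3-dihydrofuran (trans) | CC(C)(C)[Si](C)(C)Oc1ccc([C@@H]2OC(c3ccc(OCc4ccccc4)cc3)=C[C@H]2Cc2ccc(OCc3ccccc3)cc2)c(O[Si](C)(C)C(C)(C)C)c1 | intermediate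
32 | 2,4-dihydroxybenzaldehyde | O=Cc1ccc(O)cc1O | starting material
33 | 4-formyl-1,3-phenylene diacetate | CC(=O)Oc1ccc(C=O)c(OC(C)=O)c1 | intermediate
34 | (2R,3R,4S,5S)-3-[4-(benzyloxy)benzyl]-5-[4-(benzyloxy)phenyl]-2-{2,4-bis[(tert-butyldimethylsilyl)oxy]phenyl}-4-[(2,4-diacetoxyphenyl)(hydroxy)methyl]oxolane (carbinol epimers) | CC(C)(C)[Si](C)(C)Oc1ccc([C@@H]2O[C@H](c3ccc(OCc4ccccc4)cc3)[C@H](C(O)c3ccc(OC(C)=O)cc3OC(C)=O)[C@H]2Cc2ccc(OCc3ccccc3)cc2)c(O[Si](C)(C)C(C)(C)C)c1 | intermediate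
35 | (2R,3R,4R,5S)-3-[4-(benzyloxy)benzyl]-5-[4-(benzyloxy)phenyl]-2-{2,4-bis[(tert-butyldimethylsilyl)oxy]phenyl}-4-(2,4-diacetoxybenzoyl)oxolane | CC(C)(C)[Si](C)(C)Oc1ccc([C@@H]2O[C@H](c3ccc(OCc4ccccc4)cc3)[C@H](C(=O)c3ccc(OC(C)=O)cc3OC(C)=O)[C@H]2Cc2ccc(OCc3ccccc3)cc2)c(O[Si](C)(C)C(C)(C)C)c1 | intermediate
36 | (2R,3R,4R,5S)-3-[4-(benzyloxy)benzyl]-5-[4-(benzyloxy)phenyl]-4-(2,4-dihydroxybenzoyl)-2-(2,4-dihydroxyphenyl)oxolane | Oc1ccc([C@@H]2O[C@H](c3ccc(OCc4ccccc4)cc3)[C@H](C(=O)c3ccc(O)cc3O)[C@H]2Cc2ccc(OCc3ccccc3)cc2)c(O)c1 | intermediate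
37 | heptabenzyl ether of the target (phenols of the chalcone ring, ring A and the three 4-hydroxyphenyl groups benzylated; benzofuran 2S,3S; methine S by CIP with the target geometry; oxolane 2R,3R,4R,5S) | O=C(/C=C/c1ccc2c(c1)[C@H]([C@H](c1ccc(OCc3ccccc3)cc1OCc1ccccc1)c1cc([C@@H]3O[C@H](c4ccc(OCc5ccccc5)cc4)[C@H](C(=O)c4ccc(O)cc4O)[C@H]3Cc3ccc(OCc4ccccc4)cc3)c(O)cc1O)[C@@H](c1ccc(OCc3ccccc3)cc1)O2)c1ccc(OCc2ccccc2)cc1OCc1ccccc1 | intermediate
38 | (2E)-1-(2,4-dihydroxyphenyl)-3-{(2S,3S)-3-[(R)-(2,4-dihydroxyphenyl){5-[(2R,3R,4R,5S)-4-(2,4-dihydroxybenzoyl)-3-(4-hydroxybenzyl)-5-(4-hydroxyphenyl)oxolan-2-yl]-2,4-dihydroxyphenyl}methyl]-2-(4-hydroxyphenyl)-2,3-dihydro-1-benzofuran-5-yl}prop-2-en-1-one | O=C(/C=C/c1ccc2c(c1)[C@H]([C@H](c1ccc(O)cc1O)c1cc([C@@H]3O[C@H](c4ccc(O)cc4)[C@H](C(=O)c4ccc(O)cc4O)[C@H]3Cc3ccc(O)cc3)c(O)cc1O)[C@@H](c1ccc(O)cc1)O2)c1ccc(O)cc1O | target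

## Step count and risks

Total steps: 21 (benzofuran branch 1–8, oxolane branch 9–19, union 20, deprotection 21).
Longest linear sequence: 11 steps (9, 10, 11, 12, 13, 15, 17, 18, 19, 20, 21).

The three steps most likely to fail are 17, 20 and 15.

The reductive aldehyde coupling on the enol ether (step 17) has no direct precedent on this substrate. The oxocarbenium ion may lose the C4 proton, or the silane may reduce the aldehyde first. The fallback sets out from dihydrofuran 31 and aldehyde 33 and returns at carbinol 34. Irradiation at 350 nm in benzene gives, by Paternò–Büchi [2+2] photocycloaddition on the face anti to the benzyl group, the cis-fused oxetane ketal 6-(2,4-diacetoxyphenyl)-1-[4-(benzyloxy)phenyl]-4-[4-(benzyloxy)benzyl]-3-{2,4-bis[(tert-butyldimethylsilyl)oxy]phenyl}-2,7-dioxabicyclo[3.2.0]heptane F1. BF3·OEt2 and Et3SiH at −78 °C then open the strained ketal C–O bond and reduce the oxocarbenium ion anti to the C4 substituent, which gives 34.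

The Friedel–Crafts union (step 20) may give the wrong methine epimer, or the cation may lose the C3 proton and aromatise to a benzofuran. The fallback reverses the roles of the two resorcinol rings, which also reverses the facial sense at the methine; it sets out from aldehyde 11 and tetraphenol 36 and returns at 37. Acid-catalysed hydroxyalkylation of ring B of 36 with 11 (TsOH, hexafluoro-2-propanol) gives the ring B carbinol {(2S,3R)-2-[4-(benzyloxy)phenyl]-5-iodo-2,3-dihydro-1-benzofuran-3-yl}{2,4-dihydroxy-5-[oxolan-2-yl of 36]phenyl}methanol F2. Its cation is trapped by an excess of commercial 1,3-bis(benzyloxy)benzene at C4, giving the 5-iodo analogue of 37 (iodine in place of the enone side chain) F3. A Heck reaction of F3 with vinyl ketone 16 under the conditions of step 8 then gives 37.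

The Grignard addition and dehydration (step 15) depends on the epimerisable 1,4-keto aldehyde 26, which can also close to a furan. The fallback installs ring B before the aryl ketone; it sets out from lactone 22 and returns at dihydrofuran 31. Aminolysis with MeNH(OMe)·HCl and AlMe3 gives (3R)-3-[4-(benzyloxy)benzyl]-4-hydroxy-N-methoxy-N-methylbutanamide F4, and Dess–Martin oxidation gives (3R)-3-[4-(benzyloxy)benzyl]-N-methoxy-N-methyl-4-oxobutanamide F5. Grignard reagent 29 adds to the aldehyde and the alkoxide lactonises, after acid equilibration, to (4R,5R)-4-[4-(benzyloxy)benzyl]-5-{2,4-bis[(tert-butyldimethylsilyl)oxy]phenyl}oxolan-2-one F6. Aryllithium 24 adds once to F6 and TsOH dehydrates the hemiketal to 31.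

## Further compounds

F1 | step 17 | 6-(2,4-diacetoxyphenyl)-1-[4-(benzyloxy)phenyl]-4-[4-(benzyloxy)benzyl]-3-{2,4-bis[(tert-butyldimethylsilyl)oxy]phenyl}-2,7-dioxabicyclo[3.2.0]heptane (cis-fused, oxetane anti to benzyl, C6 epimers) | CC(C)(C)[Si](C)(C)Oc1ccc([C@@H]2O[C@]3(c4ccc(OCc5ccccc5)cc4)OC(c4ccc(OC(C)=O)cc4OC(C)=O)[C@@H]3[C@H]2Cc2ccc(OCc3ccccc3)cc2)c(O[Si](C)(C)C(C)(C)C)c1
F2 | step 20 | {(2S,3R)-2-[4-(benzyloxy)phenyl]-5-iodo-2,3-dihydro-1-benzofuran-3-yl}{2,4-dihydroxy-5-[oxolan-2-yl of 36]phenyl}methanol (carbinol epimers) | Ic1ccc2c(c1)[C@H](C(O)c1cc([C@@H]3O[C@H](c4ccc(OCc5ccccc5)cc4)[C@H](C(=O)c4ccc(O)cc4O)[C@H]3Cc3ccc(OCc4ccccc4)cc3)c(O)cc1O)[C@@H](c1ccc(OCc3ccccc3)cc1)O2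
F3 | step 20 | 5-iodo analogue of 37 (iodine in place of the enone side chain) | Ic1ccc2c(c1)[C@H]([C@H](c1ccc(OCc3ccccc3)cc1OCc1ccccc1)c1cc([C@@H]3O[C@H](c4ccc(OCc5ccccc5)cc4)[C@H](C(=O)c4ccc(O)cc4O)[C@H]3Cc3ccc(OCc4ccccc4)cc3)c(O)cc1O)[C@@H](c1ccc(OCc3ccccc3)cc1)O2
F4 | step 15 | (3R)-3-[4-(benzyloxy)benzyl]-4-hydroxy-N-methoxy-N-methylbutanamide | OC[C@H](Cc1ccc(OCc2ccccc2)cc1)CC(=O)N(C)OC
F5 | step 15 | (3R)-3-[4-(benzyloxy)benzyl]-N-methoxy-N-methyl-4-oxobutanamide | O=C[C@H](Cc1ccc(OCc2ccccc2)cc1)CC(=O)N(C)OC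
F6 | step 15 | (4R,5R)-4-[4-(benzyloxy)benzyl]-5-{2,4-bis[(tert-butyldimethylsilyl)oxy]phenyl}oxolan-2-one | CC(C)(C)[Si](C)(C)Oc1ccc([C@@H]2OC(=O)C[C@H]2Cc2ccc(OCc3ccccc3)cc2)c(O[Si](C)(C)C(C)(C)C)c1
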